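Assumption: carotenoid locants are used for positions (C1–C15 for the half carrying the 3,4-diol, called ring A; primed locants for the 3'-hydroxy half, called ring B); TBS = tert-butyldimethylsilyl, TBSO = its ether.

## Retrosynthetic overview

1. Target ⇐ removal of three TBS ethers ⇐ Wittig olefination (C11=C12) between a ring A C15 phosphonium salt and a ring B C25 pentaenynal.
2. C25 aldehyde ⇐ key intermolecular vinylogous Mukaiyama aldol (C15'–C15 bond) of the ring B C20 dimethyl acetal with the silyl dienol ether of tiglaldehyde, then loss of methanol; the C20 aldehyde ⇐ the same aldol (C11'–C12') of the C15 acetal with the silyl dienol ether of prenal.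
3. Ring B C15 unit ⇐ Sonogashira coupling of a cyclohexenyl triflate with (2E)-3-methylpent-2-en-4-yn-1-ol; ring A C15 unit ⇐ acetylide addition to the enone, oxidative 1,3-transposition, cis-selective ketone reduction.
4. No ring is built: both carbocycles come intact from ketoisophorone through one asymmetric transfer hydrogenation ((4S)-phorenol sets C3 and C3'); ring B is elaborated first, ring A second, and the halves are joined last.

## Route

Step 1
Reactants: 1 ketoisophorone (2,6,6-trimethylcyclohex-2-ene-1,4-dione)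
Product: 2 (4S)-4-hydroxy-2,6,6-trimethylcyclohex-2-en-1-one ((S)-phorenol)
Conditions: RuCl[(S,S)-TsDPEN](p-cymene) (1 mol%), KOH (2 mol%), i-PrOH, rt
Reagents that add atoms: none
Why: Noyori asymmetric transfer hydrogenation reduces the unhindered C4 carbonyl (C1 is shielded by the gem-dimethyl and 2-methyl groups), and with the (S,S)-ligand and the alkenyl group as the π-substituent the hydride goes to the face that gives the 4S alcohol, the centre that becomes C3 and C3'.

Step 2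
Reactants: 2 (S)-phorenol
Product: 3 (4S)-4-(TBSO)-2,6,6-trimethylcyclohex-2-en-1-one
Conditions: TBSCl, imidazole, DMF, rt
Reagents that add atoms: tert-butyldimethylsilyl chloride, CC(C)(C)[Si](C)(C)Cl
Why: Standard silylation of a secondary alcohol protects the future C3/C3' hydroxyl against the organometallic, oxidation and Lewis-acid steps.

Step 3
Reactants: 3 (4S)-4-(TBSO)-2,6,6-trimethylcyclohex-2-en-1-one
Product: 4 (4R)-4-(TBSO)-2,2,6-trimethylcyclohexan-1-one (mixture of C6 epimers)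
Conditions: H2 (1 atm), Pd/C (10 %), EtOAc, rt
Reagents that add atoms: none
Why: Catalytic hydrogenation saturates the enone C=C without touching the C4 centre (S becomes R only by CIP priority), and the new C6 centre is irrelevant because it becomes sp2 in step 4.

Step 4
Reactants: 4 (4R)-4-(TBSO)-2,2,6-trimethylcyclohexan-1-one
Product: 6 (4R)-4-(TBSO)-2,6,6-trimethylcyclohex-1-en-1-yl trifluoromethanesulfonate, via lithium enolate 5 (not isolated)
Conditions: LiN(i-Pr)2, THF, −78 → 0 °C; PhNTf2, 0 °C → rt; H2O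
Reagents that add atoms: N-phenylbis(trifluoromethanesulfonimide), O=S(=O)(N(c1ccccc1)S(=O)(=O)C(F)(F)F)C(F)(F)F
Why: Enolate O-triflation is regiochemically unambiguous because only C6 carries an α-hydrogen, so a single tetrasubstituted enol triflate (the future C5'=C6') forms.

Step 5
Reactants: 6 enol triflate; 7 (2E)-3-methylpent-2-en-4-yn-1-ol
Product: 8 (2E)-5-[(4R)-4-(TBSO)-2,6,6-trimethylcyclohex-1-en-1-yl]-3-methylpent-2-en-4-yn-1-ol
Conditions: Pd(PPh3)4 (5 mol%), CuI (10 mol%), i-Pr2NH, THF, rt (degassed)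
Reagents that add atoms: none
Why: Sonogashira coupling of the vinyl triflate with the terminal alkyne makes the C6'–C7' bond, tolerates the free allylic alcohol and keeps the 9'E geometry of the commercial enynol.

Step 6
Reactants: 8 ring B C15 enynol
Product: 9 (2E)-5-[(4R)-4-(TBSO)-2,6,6-trimethylcyclohex-1-en-1-yl]-3-methylpent-2-en-4-ynal
Conditions: MnO2 (activated), CH2Cl2, rt
Reagents that add atoms: none
Why: Chemoselective MnO2 oxidation of the primary allylic alcohol gives the enal without affecting the silyl ether or the enyne.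

Step 7
Reactants: 9 ring B C15 enynal
Product: 10 dimethyl acetal of 9 (ring B carrying a (3E)-5,5-dimethoxy-3-methylpent-3-en-1-yn-1-yl chain)
Conditions: HC(OMe)3, MeOH, PPTS (cat.), rt
Reagents that add atoms: trimethyl orthoformate, COC(OC)OC
Why: Mild acid-catalysed acetalisation with orthoformate as water scavenger gives the acetal that serves as oxocarbenium precursor for the aldol.

Step 8
Reactants: 11 prenal (3-methylbut-2-enal)
Product: 12 (1E)-3-methyl-1-(trimethylsilyloxy)buta-1,3-diene (E major)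
Conditions: TMSCl, Et3N, ZnCl2 (cat.), toluene, 40 °C
Reagents that add atoms: chlorotrimethylsilane, C[Si](C)(C)Cl
Why: O-Silylation with γ-deprotonation (silyl dienol ether formation) turns the enal into a γ-nucleophilic C5 dienolate equivalent.

Step 9
Reactants: 10 ring B C15 acetal; 12 silyl dienol ether of prenal
Product: 14 (2E,4E,6E)-3,7-dimethyl-9-[(4R)-4-(TBSO)-2,6,6-trimethylcyclohex-1-en-1-yl]nona-2,4,6-trien-8-ynal, via δ-methoxy enal 13 (not isolated)
Conditions: TMSOTf (5 mol%), CH2Cl2, −78 °C; then DBU, 4 Å molecular sieves, rt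
Reagents that add atoms: none
Why: Vinylogous Mukaiyama aldol (acetal variant): γ-attack of the dienol ether on the oxocarbenium ion forms C11'–C12', and DBU-induced 1,4-elimination (E1cB) of methanol gives the conjugated trienynal with 11'E set thermodynamically and 13'E as the major equilibrium isomer, which is isolated by chromatography.

Step 10
Reactants: 14 ring B C20 aldehyde
Product: 15 dimethyl acetal of 14 ((2E,4E,6E)-1,1-dimethoxy-3,7-dimethylnona-2,4,6-trien-8-ynyl chain on ring B)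
Conditions: HC(OMe)3, MeOH, PPTS (cat.), 0 °C → rt
Reagents that add atoms: trimethyl orthoformate, COC(OC)OC
Why: Acetalisation as in step 7 activates the C20 aldehyde for the second aldol.

Step 11
Reactants: 16 tiglaldehyde ((2E)-2-methylbut-2-enal)
Product: 17 2-methyl-1-(trimethylsilyloxy)buta-1,3-diene (E/Z mixture, both react alike)
Conditions: TMSCl, Et3N, ZnCl2 (cat.), toluene, 40 °C
Reagents that add atoms: chlorotrimethylsilane, C[Si](C)(C)Cl
Why: Silyl dienol ether formation as in step 8 gives the C5 donor that carries the C13 methyl group.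

Step 12 (key step)
Reactants: 15 ring B C20 acetal; 17 silyl dienol ether of tiglaldehyde
Product: 19 (2E,4E,6E,8E,10E)-2,7,11-trimethyl-13-[(4R)-4-(TBSO)-2,6,6-trimethylcyclohex-1-en-1-yl]trideca-2,4,6,8,10-pentaen-12-ynal, via δ-methoxy enal 18 (not isolated)
Conditions: TMSOTf (5 mol%), CH2Cl2, −78 °C; then DBU, 4 Å molecular sieves, rt
Reagents that add atoms: none
Why: Vinylogous Mukaiyama aldol joins the C20 and C5 fragments at C15'–C15, and elimination of methanol gives the all-E C25 aldehyde because the α-methyl enal (13E) and the new disubstituted 15,15' bond are both strongly E-favoured.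

Step 13
Reactants: 7 (2E)-3-methylpent-2-en-4-yn-1-ol
Product: 20 tert-butyldimethyl{[(2E)-3-methylpent-2-en-4-yn-1-yl]oxy}silane
Conditions: TBSCl, imidazole, CH2Cl2, 0 °C → rt
Reagents that add atoms: tert-butyldimethylsilyl chloride, CC(C)(C)[Si](C)(C)Cl
Why: Silylation masks the primary alcohol so that the alkyne can be lithiated and the later chromium oxidation touches only the ring.

Step 14
Reactants: 20 silylated enynol; 3 (4S)-4-(TBSO)-2,6,6-trimethylcyclohex-2-en-1-one
Product: 22 (4S)-4-(TBSO)-1-[(3E)-5-(TBSO)-3-methylpent-3-en-1-yn-1-yl]-2,6,6-trimethylcyclohex-2-en-1-ol (C1 epimers), via lithium acetylide 21 (not isolated)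
Conditions: n-BuLi, THF, −78 °C; then 3, −78 → 0 °C; H2O
Reagents that add atoms: none
Why: 1,2-Addition of the lithium acetylide to the enone carbonyl forms the C6–C7 bond, and the carbinol configuration does not matter because that carbon becomes sp2 in step 15.

Step 15
Reactants: 22 tertiary allylic propargylic alcohol
Product: 23 (6S)-6-(TBSO)-3-[(3E)-5-(TBSO)-3-methylpent-3-en-1-yn-1-yl]-2,4,4-trimethylcyclohex-2-en-1-one
Conditions: pyridinium chlorochromate C5H5NH[CrO3Cl], 4 Å molecular sieves, CH2Cl2, rt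
Reagents that add atoms: pyridinium chlorochromate, [O-][Cr](=O)(=O)Cl.c1cc[nH+]cc1 (supplies the carbonyl oxygen)
Why: Babler–Dauben oxidative 1,3-transposition ([3,3]-shift of the tertiary allylic chromate ester, then oxidation) puts the oxygen on C4 and the double bond at C5=C6 in conjugation with the alkyne, leaving the C3 silyloxy centre untouched.

Step 16
Reactants: 23 ring A ynenone
Product: 24 (1R,6S)-6-(TBSO)-3-[(3E)-5-(TBSO)-3-methylpent-3-en-1-yn-1-yl]-2,4,4-trimethylcyclohex-2-en-1-ol (cis)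
Conditions: LiBH(s-Bu)3, THF, −78 °C; H2O
Reagents that add atoms: none
Why: Substrate-controlled 1,2-reduction in which the bulky hydride attacks the carbonyl face anti to the neighbouring silyloxy group (equatorial attack; 1,4-addition is blocked by the fully substituted β-carbon), setting C4 as R, cis to the C3 oxygen.

Step 17
Reactants: 24 cis-allylic alcohol
Product: 25 (3R,4S)-3,4-bis(TBSO)-1-[(3E)-5-(TBSO)-3-methylpent-3-en-1-yn-1-yl]-2,6,6-trimethylcyclohex-1-ene
Conditions: TBSOTf, 2,6-lutidine, CH2Cl2, 0 °C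
Reagents that add atoms: tert-butyldimethylsilyl trifluoromethanesulfonate, CC(C)(C)[Si](C)(C)OS(=O)(=O)C(F)(F)F
Why: Silyl triflate silylation caps the hindered, acid-sensitive allylic C4 hydroxyl (any 3-O to 4-O silyl migration in step 16 converges here to the same bis-ether).

Step 18
Reactants: 25 tris-silyl ether
Product: 26 (2E)-5-[(3R,4S)-3,4-bis(TBSO)-2,6,6-trimethylcyclohex-1-en-1-yl]-3-methylpent-2-en-4-yn-1-ol
Conditions: HF·pyridine, pyridine, THF, 0 °C
Reagents that add atoms: none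
Why: Selective desilylation: the unhindered primary allylic TBS ether is cleaved much faster than the two hindered secondary ones under buffered fluoride conditions.

Step 19
Reactants: 26 ring A C15 allylic alcohol
Product: 27 (3R,4S)-1-[(3E)-5-bromo-3-methylpent-3-en-1-yn-1-yl]-3,4-bis(TBSO)-2,6,6-trimethylcyclohex-1-ene
Conditions: CBr4, PPh3, CH2Cl2, 0 °C
Reagents that add atoms: carbon tetrabromide, BrC(Br)(Br)Br
Why: Appel bromination converts the primary allylic alcohol to the bromide under neutral conditions that spare the silyl ethers and the double-bond geometry.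

Step 20
Reactants: 27 allylic bromide
Product: 28 {(2E)-5-[(3R,4S)-3,4-bis(TBSO)-2,6,6-trimethylcyclohex-1-en-1-yl]-3-methylpent-2-en-4-yn-1-yl}triphenylphosphonium bromide
Conditions: PPh3, EtOAc, rt
Reagents that add atoms: triphenylphosphine, c1ccc(cc1)P(c1ccccc1)c1ccccc1
Why: SN2 quaternisation of triphenylphosphine by the primary allylic bromide gives the crystalline Wittig salt.

Step 21
Reactants: 28 ring A C15 phosphonium bromide; 19 ring B C25 aldehyde
Product: 30 (all-E,3S,4R,3'R)-3,4,3'-tris(TBSO)-7,8,7',8'-tetradehydro-β,β-carotene, via phosphonium ylide 29 (not isolated)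
Conditions: NaOMe, MeOH/CH2Cl2, 0 °C → rt, dark, argon
Reagents that add atoms: none
Why: Wittig olefination with the semi-stabilised allylic ylide forms C11=C12 mainly E, and the minor hindered 11Z isomer is removed by chromatography or crystallisation.

Step 22
Reactants: 30 tris-silylated carotenoid
Product: 31 (all-E,3S,4R,3'R)-7,8,7',8'-tetradehydro-β,β-carotene-3,4,3'-triol (CNP0323983.1)
Conditions: Bu4NF, AcOH, THF, rt → 40 °C, dark, argon
Reagents that add atoms: none
Why: Fluoride-mediated desilylation under buffered, non-acidic conditions frees the three hydroxyls without ionising the allylic C4 alcohol or isomerising the polyene.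

## Compound list

1 | ketoisophorone (2,6,6-trimethylcyclohex-2-ene-1,4-dione) | CC1=CC(=O)CC(C)(C)C1=O | starting material
2 | (4S)-4-hydroxy-2,6,6-trimethylcyclohex-2-en-1-one | O=C1C(C)=C[C@@H](O)CC1(C)C | intermediate
3 | (4S)-4-(TBSO)-2,6,6-trimethylcyclohex-2-en-1-one | O=C1C(C)=C[C@@H](O[Si](C)(C)C(C)(C)C)CC1(C)C | intermediate
4 | (4R)-4-(TBSO)-2,2,6-trimethylcyclohexan-1-one, C6 epimers | O=C1C(C)C[C@@H](O[Si](C)(C)C(C)(C)C)CC1(C)C | intermediate
5 | lithium (4R)-4-(TBSO)-2,6,6-trimethylcyclohex-1-en-1-olate | [Li]OC1=C(C)C[C@@H](O[Si](C)(C)C(C)(C)C)CC1(C)C | intermediate (not isolated)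
6 | (4R)-4-(TBSO)-2,6,6-trimethylcyclohex-1-en-1-yl trifluoromethanesulfonate | O=S(=O)(OC1=C(C)C[C@@H](O[Si](C)(C)C(C)(C)C)CC1(C)C)C(F)(F)F | intermediate
7 | (2E)-3-methylpent-2-en-4-yn-1-ol | C#C/C(C)=C/CO | starting material
8 | (2E)-5-[(4R)-4-(TBSO)-2,6,6-trimethylcyclohex-1-en-1-yl]-3-methylpent-2-en-4-yn-1-ol | OC/C=C(C)/C#CC1=C(C)C[C@@H](O[Si](C)(C)C(C)(C)C)CC1(C)C | intermediate
9 | (2E)-5-[(4R)-4-(TBSO)-2,6,6-trimethylcyclohex-1-en-1-yl]-3-methylpent-2-en-4-ynal | O=C/C=C(C)/C#CC1=C(C)C[C@@H](O[Si](C)(C)C(C)(C)C)CC1(C)C | intermediate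
10 | dimethyl acetal of 9 | COC(OC)/C=C(C)/C#CC1=C(C)C[C@@H](O[Si](C)(C)C(C)(C)C)CC1(C)C | intermediate
11 | prenal (3-methylbut-2-enal) | CC(C)=CC=O | starting material
12 | (1E)-3-methyl-1-(trimethylsilyloxy)buta-1,3-diene | C=C(C)/C=C/O[Si](C)(C)C | intermediate
13 | (6E)-5-methoxy-3,7-dimethyl-9-[(4R)-4-(TBSO)-2,6,6-trimethylcyclohex-1-en-1-yl]nona-2,6-dien-8-ynal, mixture at C5 and at the 2-ene | O=CC=C(C)CC(OC)/C=C(C)/C#CC1=C(C)C[C@@H](O[Si](C)(C)C(C)(C)C)CC1(C)C | intermediate (not isolated)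
14 | (2E,4E,6E)-3,7-dimethyl-9-[(4R)-4-(TBSO)-2,6,6-trimethylcyclohex-1-en-1-yl]nona-2,4,6-trien-8-ynal | O=C/C=C(C)/C=C/C=C(C)/C#CC1=C(C)C[C@@H](O[Si](C)(C)C(C)(C)C)CC1(C)C | intermediate
15 | dimethyl acetal of 14 | COC(OC)/C=C(C)/C=C/C=C(C)/C#CC1=C(C)C[C@@H](O[Si](C)(C)C(C)(C)C)CC1(C)C | intermediate
16 | tiglaldehyde ((2E)-2-methylbut-2-enal) | C/C=C(\C)C=O | starting material
17 | 2-methyl-1-(trimethylsilyloxy)buta-1,3-diene (E/Z mixture, E drawn) | C=C/C(C)=C/O[Si](C)(C)C | intermediate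
18 | (2E,6E,8E,10E)-5-methoxy-2,7,11-trimethyl-13-[(4R)-4-(TBSO)-2,6,6-trimethylcyclohex-1-en-1-yl]trideca-2,6,8,10-tetraen-12-ynal, C5 epimers | O=C/C(C)=C/CC(OC)/C=C(C)/C=C/C=C(C)/C#CC1=C(C)C[C@@H](O[Si](C)(C)C(C)(C)C)CC1(C)C | intermediate (not isolated)
19 | (2E,4E,6E,8E,10E)-2,7,11-trimethyl-13-[(4R)-4-(TBSO)-2,6,6-trimethylcyclohex-1-en-1-yl]trideca-2,4,6,8,10-pentaen-12-ynal | O=C/C(C)=C/C=C/C=C(C)/C=C/C=C(C)/C#CC1=C(C)C[C@@H](O[Si](C)(C)C(C)(C)C)CC1(C)C | intermediate
20 | tert-butyldimethyl{[(2E)-3-methylpent-2-en-4-yn-1-yl]oxy}silane | C#C/C(C)=C/CO[Si](C)(C)C(C)(C)C | intermediate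
21 | lithium acetylide of 20 | [Li]C#C/C(C)=C/CO[Si](C)(C)C(C)(C)C | intermediate (not isolated)
22 | (4S)-4-(TBSO)-1-[(3E)-5-(TBSO)-3-methylpent-3-en-1-yn-1-yl]-2,6,6-trimethylcyclohex-2-en-1-ol, C1 epimers | CC1=C[C@@H](O[Si](C)(C)C(C)(C)C)CC(C)(C)C1(O)C#C/C(C)=C/CO[Si](C)(C)C(C)(C)C | intermediate
23 | (6S)-6-(TBSO)-3-[(3E)-5-(TBSO)-3-methylpent-3-en-1-yn-1-yl]-2,4,4-trimethylcyclohex-2-en-1-one | O=C1C(C)=C(C#C/C(C)=C/CO[Si](C)(C)C(C)(C)C)C(C)(C)C[C@@H]1O[Si](C)(C)C(C)(C)C | intermediate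
24 | (1R,6S)-6-(TBSO)-3-[(3E)-5-(TBSO)-3-methylpent-3-en-1-yn-1-yl]-2,4,4-trimethylcyclohex-2-en-1-ol | O[C@@H]1C(C)=C(C#C/C(C)=C/CO[Si](C)(C)C(C)(C)C)C(C)(C)C[C@@H]1O[Si](C)(C)C(C)(C)C | intermediate
25 | (3R,4S)-3,4-bis(TBSO)-1-[(3E)-5-(TBSO)-3-methylpent-3-en-1-yn-1-yl]-2,6,6-trimethylcyclohex-1-ene | CC(C)(C)[Si](C)(C)O[C@@H]1C(C)=C(C#C/C(C)=C/CO[Si](C)(C)C(C)(C)C)C(C)(C)C[C@@H]1O[Si](C)(C)C(C)(C)C | intermediate
26 | (2E)-5-[(3R,4S)-3,4-bis(TBSO)-2,6,6-trimethylcyclohex-1-en-1-yl]-3-methylpent-2-en-4-yn-1-ol | CC(C)(C)[Si](C)(C)O[C@@H]1C(C)=C(C#C/C(C)=C/CO)C(C)(C)C[C@@H]1O[Si](C)(C)C(C)(C)C | intermediate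
27 | (3R,4S)-1-[(3E)-5-bromo-3-methylpent-3-en-1-yn-1-yl]-3,4-bis(TBSO)-2,6,6-trimethylcyclohex-1-ene | CC(C)(C)[Si](C)(C)O[C@@H]1C(C)=C(C#C/C(C)=C/CBr)C(C)(C)C[C@@H]1O[Si](C)(C)C(C)(C)C | intermediate
28 | {(2E)-5-[(3R,4S)-3,4-bis(TBSO)-2,6,6-trimethylcyclohex-1-en-1-yl]-3-methylpent-2-en-4-yn-1-yl}triphenylphosphonium bromide | CC(C)(C)[Si](C)(C)O[C@@H]1C(C)=C(C#C/C(C)=C/C[P+](c2ccccc2)(c2ccccc2)c2ccccc2)C(C)(C)C[C@@H]1O[Si](C)(C)C(C)(C)C.[Br-] | intermediate
29 | phosphonium ylide of 28 | CC(C)(C)[Si](C)(C)O[C@@H]1C(C)=C(C#C/C(C)=C/C=P(c2ccccc2)(c2ccccc2)c2ccccc2)C(C)(C)C[C@@H]1O[Si](C)(C)C(C)(C)C | intermediate (not isolated)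
30 | (all-E,3S,4R,3'R)-3,4,3'-tris(TBSO)-7,8,7',8'-tetradehydro-β,β-carotene | CC(C)(C)[Si](C)(C)O[C@@H]1C(C)=C(C#C/C(C)=C/C=C/C(C)=C/C=C/C=C(C)/C=C/C=C(C)/C#CC2=C(C)C[C@@H](O[Si](C)(C)C(C)(C)C)CC2(C)C)C(C)(C)C[C@@H]1O[Si](C)(C)C(C)(C)C | intermediate
31 | (all-E,3S,4R,3'R)-7,8,7',8'-tetradehydro-β,β-carotene-3,4,3'-triol | CC1=C(C#C/C(C)=C/C=C/C(C)=C/C=C/C=C(C)/C=C/C=C(\C)C#CC2=C(C)[C@@H](O)[C@@H](O)CC2(C)C)C(C)(C)C[C@H](O)C1 | target

## Step count and risks

Total steps: 22. Longest linear sequence: 12 steps (1 → 2 → 3 → 4 → 6 → 8 → 9 → 10 → 14 → 15 → 19 → 30 → 31).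

The three steps most likely to fail:

Step 9 (first vinylogous aldol). The risks are α- instead of γ-attack of the dienol ether, a 13'E/13'Z mixture after elimination and some erosion of the 9'E geometry under Lewis acid and DBU. The fallback sets out from aldehyde 9 and replaces the aldol by a C5 Horner–Wadsworth–Emmons olefination. Aldehyde 9 is treated with the sodium salt of diethyl [(2E)-3-cyano-2-methylprop-2-en-1-yl]phosphonate (NaH, THF, 0 °C → rt) to give (2E,4E,6E)-3,7-dimethyl-9-[(4R)-4-(TBSO)-2,6,6-trimethylcyclohex-1-en-1-yl]nona-2,4,6-trien-8-ynenitrile F1. The all-E nitrile is purified and reduced with i-Bu2AlH (CH2Cl2, −78 °C, then aqueous work-up), which returns the route at aldehyde 14.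

Step 15 (oxidative transposition). The tertiary alcohol is both allylic and propargylic, so the chromate could migrate toward the alkyne, or the acidic reagent could ionise the carbinol. The fallback sets out from 22 and separates transposition from oxidation. Ph3SiOReO3 (2 mol%, Et2O, 0 °C) catalyses a redox-neutral 1,3-hydroxyl shift to the thermodynamically favoured conjugated secondary alcohol, (6S)-6-(TBSO)-3-[(3E)-5-(TBSO)-3-methylpent-3-en-1-yn-1-yl]-2,4,4-trimethylcyclohex-2-en-1-ol as a C1 epimer mixture F2. This is oxidised with MnO2 (CH2Cl2, rt) and comes back to the route at ketone 23.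

Step 16 (cis-selective reduction). The facial selectivity of the bulky hydride on this half-chair enone is argued by analogy and not proven; the trans-alcohol or 1,6-reduction of the ynenone could compete. The fallback sets out from 23 and makes the trans isomer deliberately, then inverts it. Luche reduction (NaBH4, CeCl3·7H2O, MeOH, −78 °C; axial attack) gives the trans-alcohol (1S,6S)-6-(TBSO)-3-[(3E)-5-(TBSO)-3-methylpent-3-en-1-yn-1-yl]-2,4,4-trimethylcyclohex-2-en-1-ol F3. Mitsunobu inversion (4-nitrobenzoic acid, PPh3, diisopropyl azodicarboxylate, THF, 0 °C) gives the cis ester (1R,6S)-6-(TBSO)-3-[(3E)-5-(TBSO)-3-methylpent-3-en-1-yn-1-yl]-2,4,4-trimethylcyclohex-2-en-1-yl 4-nitrobenzoate F4. Methanolysis (K2CO3, MeOH, 0 °C) returns the route at alcohol 24.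

Further compounds
F1 | step 9 | (2E,4E,6E)-3,7-dimethyl-9-[(4R)-4-(TBSO)-2,6,6-trimethylcyclohex-1-en-1-yl]nona-2,4,6-trien-8-ynenitrile | N#C/C=C(C)/C=C/C=C(C)/C#CC1=C(C)C[C@@H](O[Si](C)(C)C(C)(C)C)CC1(C)C
F2 | step 15 | (6S)-6-(TBSO)-3-[(3E)-5-(TBSO)-3-methylpent-3-en-1-yn-1-yl]-2,4,4-trimethylcyclohex-2-en-1-ol, C1 epimers | OC1C(C)=C(C#C/C(C)=C/CO[Si](C)(C)C(C)(C)C)C(C)(C)C[C@@H]1O[Si](C)(C)C(C)(C)C
F3 | step 16 | (1S,6S)-6-(TBSO)-3-[(3E)-5-(TBSO)-3-methylpent-3-en-1-yn-1-yl]-2,4,4-trimethylcyclohex-2-en-1-ol | O[C@H]1C(C)=C(C#C/C(C)=C/CO[Si](C)(C)C(C)(C)C)C(C)(C)C[C@@H]1O[Si](C)(C)C(C)(C)C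
F4 | step 16 | (1R,6S)-6-(TBSO)-3-[(3E)-5-(TBSO)-3-methylpent-3-en-1-yn-1-yl]-2,4,4-trimethylcyclohex-2-en-1-yl 4-nitrobenzoate | O=C(O[C@@H]1C(C)=C(C#C/C(C)=C/CO[Si](C)(C)C(C)(C)C)C(C)(C)C[C@@H]1O[Si](C)(C)C(C)(C)C)c1ccc(cc1)[N+](=O)[O-]
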